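**Retrosynthetic overview**
1. The target is (1S,4S,5R,8S)-8-(3,4-dihydroxyphenyl)-4-(3,4,5-trihydroxyphenyl)-3,7-dioxabicyclo[3.3.0]octan-2-one (C2=O, O3, C4–aryl, C5, C6H2, O7, C8–aryl, C1). The rings are cis-fused and both aryl groups are exo.
2. Enabling feature: the γ-lactone ring C2–O3–C4–C5–C1 is an oxidised 1,4-diol (C2–OH and C4–OH). C4 carries both O3 and the aryl group, so C4–O3 can be read as a former C4–B bond and aryl–C4 as the result of a 1,2-shift from that boron. The ring-fusion bond C1–C5 lies next to it.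
3. Key disconnection: aryl–C4 and C1–C5 are cut together. This leads to an aryllithium and an acyclic (E)-alkenylboronate (C5=C4–B) tied through O7 to an oxirane (C1–C2–O). Opening the oxirane drives the aryl shift and closes the tetrahydrofuran ring first.
4. The lactone ring is closed second, by oxidative lactonisation of the 1,4-diol. Global debenzylation comes last.
5. The epoxy ether comes from 3,4-bis(benzyloxy)benzaldehyde by vinyl addition, Sharpless kinetic resolution (the source of absolute configuration), propargylation and hydroboration.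

Key step: step 7

Remark: the bicycle atom numbers given in line 1 are used for the same atoms in all precursors.

Step 1
Reactants: 1 5-bromo-1,2,3-trimethoxybenzene
Product: 2 5-bromobenzene-1,2,3-triol
Conditions: BBr3, CH2Cl2, −78 °C → rt; then H2O
Reagents that add atoms: none
Why: BBr3 ether cleavage, in which boron binds each methoxy oxygen and bromide removes the methyl group by SN2 while the aryl bromide stays inert.

Step 2
Reactants: 2 5-bromobenzene-1,2,3-triol
Product: 3 1,2,3-tris(benzyloxy)-5-bromobenzene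
Conditions: BnBr, K2CO3, DMF, 60 °C, N2
Reagents that add atoms: benzyl bromide BrCc1ccccc1
Why: Williamson ether synthesis, giving benzyl ethers that tolerate aryllithium, borate and peroxide chemistry and leave together at the end.

Step 3
Reactants: 4 3,4-bis(benzyloxy)benzaldehyde
Product: 5 rac-1-[3,4-bis(benzyloxy)phenyl]prop-2-en-1-ol
Conditions: vinylmagnesium bromide, THF, 0 °C; then aq NH4Cl
Reagents that add atoms: vinylmagnesium bromide C=C[Mg]Br
Why: Grignard 1,2-addition to the aldehyde, which forms the carbinol centre (C8) as a racemate that step 4 resolves.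

Step 4
Reactants: 5 rac-1-[3,4-bis(benzyloxy)phenyl]prop-2-en-1-ol
Product: 6 (R)-[3,4-bis(benzyloxy)phenyl][(2S)-oxiran-2-yl]methanol (erythro)
Conditions: Ti(OiPr)4 (cat.), D-(−)-DIPT (cat.), TBHP (0.45 equiv), 4 Å MS, CH2Cl2, −20 °C
Reagents that add atoms: tert-butyl hydroperoxide CC(C)(C)OO
Why: Sharpless kinetic resolution, in which the titanium D-(−)-tartrate catalyst epoxidises the (S)-alcohol much faster than the (R)-alcohol and from one alkene face only, so it should give the erythro epoxy alcohol, fixing C8 and (before its later inversion) C1, while the (R)-alcohol stays behind and is separated.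

Step 5
Reactants: 6 (R)-[3,4-bis(benzyloxy)phenyl][(2S)-oxiran-2-yl]methanol
Product: 7 (2S)-2-{(R)-[3,4-bis(benzyloxy)phenyl](prop-2-yn-1-yloxy)methyl}oxirane
Conditions: NaH, propargyl bromide, Bu4NI (cat.), THF, 0 °C
Reagents that add atoms: propargyl bromide C#CCBr
Why: Williamson ether synthesis, in which alkylation of the alkoxide by the reactive propargylic bromide at 0 °C should outrun Payne rearrangement and leaves both stereocentres untouched.

Step 6
Reactants: 7 (2S)-2-{(R)-[3,4-bis(benzyloxy)phenyl](prop-2-yn-1-yloxy)methyl}oxirane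
Product: 8 pinacol (E)-3-{(R)-[3,4-bis(benzyloxy)phenyl][(2S)-oxiran-2-yl]methoxy}prop-1-en-1-ylboronate
Conditions: pinacolborane, Cy2BH (10 mol %), THF, rt
Reagents that add atoms: pinacolborane [H]B1OC(C)(C)C(C)(C)O1
Why: dialkylborane-catalysed hydroboration of a terminal alkyne, a syn anti-Markovnikov addition that gives only the E-alkenylboronate, under conditions where dialkylboranes attack epoxides and ethers too slowly to matter.

Step 7
Reactants: 3 1,2,3-tris(benzyloxy)-5-bromobenzene; 8 pinacol (E)-3-{(R)-[3,4-bis(benzyloxy)phenyl][(2S)-oxiran-2-yl]methoxy}prop-1-en-1-ylboronate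
Product: 12 (S)-{(3R,4R,5S)-5-[3,4-bis(benzyloxy)phenyl]-4-(hydroxymethyl)oxolan-3-yl}[3,4,5-tris(benzyloxy)phenyl]methanol, via aryllithium 9 (not isolated), via boronate complex 10 (not isolated), via boronic ester alkoxide 11 (not isolated)
Conditions: 3, n-BuLi, THF, −78 °C; 8, −78 °C; LiOTf, −78 → 60 °C; then NaOH, H2O2, 0 °C → rt
Reagents that add atoms: hydrogen peroxide OO
Why: Proposed new method: aryllithium 9 adds to the vacant boron orbital of 8, and in boronate complex 10 the electron-rich C5=C4 π bond attacks the lithium-activated oxirane at its inner carbon C1 while the aryl group shifts 1,2 from boron to C4, so that release of the oxirane strain (about 27 kcal/mol) pays in one event for the ring-fusion bond C1–C5 and the aryl–C4 bond, after which alkaline peroxide replaces boron at C4 by OH with retention. The closest known reaction types are the electrophile-induced, anti-selective 1,2-metalate rearrangement of vinyl boronate complexes (three-component conjunctive couplings with carbon electrophiles) and the 1,4-diol synthesis from lithium trialkylvinylborates and oxiranes; new here are the intramolecular setting, the pinacol boronate with a migrating aryl group and the attack on the inner epoxide carbon. The tetrahydrofuran ring (O7, C8, C1, C5, C6) closes 5-exo-tet, the only mode in which C5, C1 and the leaving oxygen can become collinear (as in the Stork epoxynitrile cyclisation), so 6-endo attack at C2 should not compete. C1 is set by SN2 inversion of the (S)-oxirane carbon, which places C2 trans to the aryl group on C8; C5 is set by a chair-like transition state of the kind known from 5-hexenyl ring closures, with the C8 aryl group, the oxirane CH2 and the E-boryl terminus all pseudo-equatorial, which puts C4 cis to C2 and trans to the C8 aryl group; C4 is set by anti addition across the E double bond (the migrating aryl group is antiperiplanar to the new C1–C5 bond), which corresponds to the exo aryl group of the lactone. The step needs 9 to choose boron over the epoxide (secured at −78 °C by the much higher electrophilicity of the boronic ester), aryl rather than pinacol oxygen to migrate (inherent), and a leaving group that only ring strain provides, which is why nothing stronger than a lithium salt is used, so that the allylic and benzylic ether oxygen O7 cannot leave in an SN2'-type fragmentation and the C8 aryl group is not pushed into a semipinacol shift.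

Step 8
Reactants: 12 (S)-{(3R,4R,5S)-5-[3,4-bis(benzyloxy)phenyl]-4-(hydroxymethyl)oxolan-3-yl}[3,4,5-tris(benzyloxy)phenyl]methanol
Product: 14 (1S,4S,5R,8S)-8-[3,4-bis(benzyloxy)phenyl]-4-[3,4,5-tris(benzyloxy)phenyl]-3,7-dioxabicyclo[3.3.0]octan-2-one, via lactol 13 (not isolated)
Conditions: Cu(MeCN)4OTf, 2,2'-bipyridine, TEMPO (5 mol % each), N-methylimidazole (10 mol %), air, MeCN–CH2Cl2, rt
Reagents that add atoms: none
Why: copper/nitroxyl aerobic oxidative lactonisation of a 1,4-diol, in which the hindered TEMPO catalyst oxidises only the primary alcohol, the cis C4–OH closes the aldehyde at once to lactol 13 (which protects C1 from epimerisation), and a second oxidation gives the lactone without touching C4.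

Step 9
Reactants: 14 (1S,4S,5R,8S)-8-[3,4-bis(benzyloxy)phenyl]-4-[3,4,5-tris(benzyloxy)phenyl]-3,7-dioxabicyclo[3.3.0]octan-2-one
Product: 15 (1S,4S,5R,8S)-8-(3,4-dihydroxyphenyl)-4-(3,4,5-trihydroxyphenyl)-3,7-dioxabicyclo[3.3.0]octan-2-one
Conditions: H2 (1 atm), 10 % Pd/C, THF–MeOH, rt, stopped as soon as 14 is consumed
Reagents that add atoms: none
Why: catalytic hydrogenolysis, in which the five primary O-benzyl aryl ethers should cleave faster than the hindered secondary ring C–O bonds at C4 and C8 under neutral conditions that leave all four stereocentres alone.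

**Compound list**
1 | 5-bromo-1,2,3-trimethoxybenzene | COc1cc(Br)cc(OC)c1OC | starting material
2 | 5-bromobenzene-1,2,3-triol | Oc1cc(Br)cc(O)c1O | intermediate
3 | 1,2,3-tris(benzyloxy)-5-bromobenzene | Brc1cc(OCc2ccccc2)c(OCc2ccccc2)c(OCc2ccccc2)c1 | intermediate
4 | 3,4-bis(benzyloxy)benzaldehyde | O=Cc1ccc(OCc2ccccc2)c(OCc2ccccc2)c1 | starting material
5 | rac-1-[3,4-bis(benzyloxy)phenyl]prop-2-en-1-ol | C=CC(O)c1ccc(OCc2ccccc2)c(OCc2ccccc2)c1 | intermediate
6 | (R)-[3,4-bis(benzyloxy)phenyl][(2S)-oxiran-2-yl]methanol | O[C@H](c1ccc(OCc2ccccc2)c(OCc2ccccc2)c1)[C@@H]1CO1 | intermediate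
7 | (2S)-2-{(R)-[3,4-bis(benzyloxy)phenyl](prop-2-yn-1-yloxy)methyl}oxirane | C#CCO[C@H](c1ccc(OCc2ccccc2)c(OCc2ccccc2)c1)[C@@H]1CO1 | intermediate
8 | pinacol (E)-3-{(R)-[3,4-bis(benzyloxy)phenyl][(2S)-oxiran-2-yl]methoxy}prop-1-en-1-ylboronate | CC1(C)OB(/C=C/CO[C@H](c2ccc(OCc3ccccc3)c(OCc3ccccc3)c2)[C@@H]2CO2)OC1(C)C | intermediate
9 | 3,4,5-tris(benzyloxy)phenyllithium | [Li]c1cc(OCc2ccccc2)c(OCc2ccccc2)c(OCc2ccccc2)c1 | intermediate
10 | lithium boronate complex of 8 and 9 (aryl and E-alkenyl group on tetracoordinate pinacolato boron) | [Li+].CC1(C)O[B-](/C=C/CO[C@H](c2ccc(OCc3ccccc3)c(OCc3ccccc3)c2)[C@@H]2CO2)(c2cc(OCc3ccccc3)c(OCc3ccccc3)c(OCc3ccccc3)c2)OC1(C)C | intermediate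
11 | lithium {(2S,3R,4R)-2-[3,4-bis(benzyloxy)phenyl]-4-[(S)-(pinacolatoboryl)(3,4,5-tris(benzyloxy)phenyl)methyl]oxolan-3-yl}methanolate | [Li+].[O-]C[C@@H]1[C@@H](c2ccc(OCc3ccccc3)c(OCc3ccccc3)c2)OC[C@@H]1[C@H](B1OC(C)(C)C(C)(C)O1)c1cc(OCc2ccccc2)c(OCc2ccccc2)c(OCc2ccccc2)c1 | intermediate
12 | (S)-{(3R,4R,5S)-5-[3,4-bis(benzyloxy)phenyl]-4-(hydroxymethyl)oxolan-3-yl}[3,4,5-tris(benzyloxy)phenyl]methanol | OC[C@@H]1[C@@H](c2ccc(OCc3ccccc3)c(OCc3ccccc3)c2)OC[C@@H]1[C@H](O)c1cc(OCc2ccccc2)c(OCc2ccccc2)c(OCc2ccccc2)c1 | intermediate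
13 | (1S,4S,5R,8S)-8-[3,4-bis(benzyloxy)phenyl]-4-[3,4,5-tris(benzyloxy)phenyl]-3,7-dioxabicyclo[3.3.0]octan-2-ol (both C2 epimers) | OC1O[C@H](c2cc(OCc3ccccc3)c(OCc3ccccc3)c(OCc3ccccc3)c2)[C@H]2CO[C@H](c3ccc(OCc4ccccc4)c(OCc4ccccc4)c3)[C@@H]12 | intermediate
14 | (1S,4S,5R,8S)-8-[3,4-bis(benzyloxy)phenyl]-4-[3,4,5-tris(benzyloxy)phenyl]-3,7-dioxabicyclo[3.3.0]octan-2-one | O=C1O[C@H](c2cc(OCc3ccccc3)c(OCc3ccccc3)c(OCc3ccccc3)c2)[C@H]2CO[C@H](c3ccc(OCc4ccccc4)c(OCc4ccccc4)c3)[C@@H]12 | intermediate
15 | (1S,4S,5R,8S)-8-(3,4-dihydroxyphenyl)-4-(3,4,5-trihydroxyphenyl)-3,7-dioxabicyclo[3.3.0]octan-2-one | O=C1O[C@H](c2cc(O)c(O)c(O)c2)[C@H]2CO[C@H](c3ccc(O)c(O)c3)[C@@H]12 | target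

Total step count: 9. Longest linear sequence: 7 (steps 3 to 9, from 4).

**Steps most likely to fail**

1. Step 7. The pinacol boronate complex may be too weak a nucleophile for an epoxide activated only by lithium, so ring closure could lose to slow decomposition on heating. Closure through a boat-like transition state would erode the cis relation C2/C4. Stronger activation would invite fragmentation at O7 or a semipinacol aryl shift.
The fallback sets out from 7 (and 3), returns at 12, and uses known chemistry only.
- Titanocene(III) chloride (Cp2TiCl2, Zn, THF) opens the epoxide of 7 homolytically. The β-titanoxy radical closes 5-exo-dig (Nugent–RajanBabu reaction, established for lignan-type epoxy propargyl ethers) to [(2S,3R)-2-[3,4-bis(benzyloxy)phenyl]-4-methylideneoxolan-3-yl]methanol F1.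
- TBSCl and imidazole give the silyl ether of this alcohol F2.
- 9-BBN followed by NaOH/H2O2 adds from the face opposite the silyloxymethyl group and gives the cis primary alcohol F3.
- iPr2NCOCl and Et3N give its N,N-diisopropylcarbamate F4.
- Separately, 3 is converted with n-BuLi and iPrOBpin into 3,4,5-tris(benzyloxy)phenylboronic acid pinacol ester F5.
- Lithiation–borylation follows: s-BuLi/(+)-sparteine on F4, addition of F5, then warming for the 1,2-metalate rearrangement. This makes the same aryl–C4 bond under reagent control and gives the benzylic boronic ester F6.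
- F6 is oxidised in the same flask (NaOH/H2O2) to the benzylic alcohol silyl ether F7. TBAF then gives 12.

2. Step 4. The resolution may be slow or poorly selective for this electron-rich aryl vinyl carbinol. The acid-sensitive benzylic epoxy alcohol may also be opened by the titanium Lewis acid during the long reaction time.
The fallback sets out from 5 and returns at 6, and separates resolution from epoxidation.
- Candida antarctica lipase B with vinyl acetate in MTBE leaves (S)-1-[3,4-bis(benzyloxy)phenyl]prop-2-en-1-ol F8.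
- The same treatment converts the other enantiomer into (R)-1-[3,4-bis(benzyloxy)phenyl]prop-2-en-1-yl acetate F9, which is removed by chromatography.
- Hydroxyl-directed epoxidation of F8 with VO(acac)2/TBHP, which is erythro-selective for terminal secondary allylic alcohols, can be run to full conversion and gives 6.

3. Step 9. Over-reduction is the danger: the benzylic ring bonds C4–O3 and C8–O7 could undergo hydrogenolysis once the phenols are free.
The fallback sets out from 14 and returns at 15. It is a non-reductive Lewis-acid debenzylation with BCl3 and pentamethylbenzene as cation scavenger in CH2Cl2 at −78 °C, followed by a methanol quench.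

**Further compounds**
F1 | step 7 | [(2S,3R)-2-[3,4-bis(benzyloxy)phenyl]-4-methylideneoxolan-3-yl]methanol | OC[C@@H]1[C@@H](c2ccc(OCc3ccccc3)c(OCc3ccccc3)c2)OCC1=C
F2 | step 7 | tert-butyldimethylsilyl ether of F1 | CC(C)(C)[Si](C)(C)OC[C@@H]1[C@@H](c2ccc(OCc3ccccc3)c(OCc3ccccc3)c2)OCC1=C
F3 | step 7 | cis primary alcohol from hydroboration of F2 | CC(C)(C)[Si](C)(C)OC[C@@H]1[C@@H](c2ccc(OCc3ccccc3)c(OCc3ccccc3)c2)OC[C@@H]1CO
F4 | step 7 | N,N-diisopropylcarbamate of F3 | CC(C)(C)[Si](C)(C)OC[C@@H]1[C@@H](c2ccc(OCc3ccccc3)c(OCc3ccccc3)c2)OC[C@@H]1COC(=O)N(C(C)C)C(C)C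
F5 | step 7 | 3,4,5-tris(benzyloxy)phenylboronic acid pinacol ester | CC1(C)OB(c2cc(OCc3ccccc3)c(OCc3ccccc3)c(OCc3ccccc3)c2)OC1(C)C
F6 | step 7 | benzylic boronic ester from lithiation–borylation (silyl ether analogue of 11) | CC(C)(C)[Si](C)(C)OC[C@@H]1[C@@H](c2ccc(OCc3ccccc3)c(OCc3ccccc3)c2)OC[C@@H]1[C@H](B1OC(C)(C)C(C)(C)O1)c1cc(OCc2ccccc2)c(OCc2ccccc2)c(OCc2ccccc2)c1
F7 | step 7 | mono-TBS ether of 12 (primary OH silylated) | CC(C)(C)[Si](C)(C)OC[C@@H]1[C@@H](c2ccc(OCc3ccccc3)c(OCc3ccccc3)c2)OC[C@@H]1[C@H](O)c1cc(OCc2ccccc2)c(OCc2ccccc2)c(OCc2ccccc2)c1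
F8 | step 4 | (S)-1-[3,4-bis(benzyloxy)phenyl]prop-2-en-1-ol | O[C@H](c1ccc(OCc2ccccc2)c(OCc2ccccc2)c1)C=C
F9 | step 4 | (R)-1-[3,4-bis(benzyloxy)phenyl]prop-2-en-1-yl acetate | CC(=O)O[C@@H](c1ccc(OCc2ccccc2)c(OCc2ccccc2)c1)C=C
F0 | step 9 | none | none
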